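3 questions stand on one flask, and one balance carries the reckoning.

| flask | left-handed substrate | right-handed substrate | coupling partner | free catalyst | impurity | remark | time |
|---|---|---|---|---|---|---|---|
| theta | 32 mM | 32 mM | 1.2 equiv | 0.5 mol% | 17 µM | the very flask that is asked about, followed so far |  |
| gamma | 32 mM | 32 mM | 1.2 equiv | 0.5 mol% | 8.5 µM | run made earlier |  |
| flask | 32 mM | 32 mM | 1.20 equiv | 0.5 mol% | 17 µM |  | 2.0 h |

| run | time / min | left-handed product / % | right-handed product / % |
|---|---|---|---|
| theta | 1.00 | 4.1 | 3.1 |
| theta | 3.00 | 11.1 | 6.4 |
| theta | 5.00 | 15.5 | 9.9 |
| theta | 8.00 | 23.9 | 11.0 |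
| theta | 12.0 | 27.8 | 15.8 |
| theta | 15.0 | 28.8 | 16.8 |
| gamma | 6.00 | 18.6 | 11.4 |
| gamma | 15.0 | 31.1 | 16.2 |
| gamma | 30.0 | 34.5 | 17.8 |
| gamma | 50.0 | 37.1 | 17.9 |
| gamma | 60.0 | 36.2 | 17.5 |
| gamma | 80.0 | 37.6 | 18.6 |

(readings scatter by 1 percentage point)

- excess of left-handed product over right-handed product in the product at 2.5 min
- excess of left-handed product over right-handed product in the product at 2.0 h
- part of the left-handed substrate and right-handed substrate charged together that has reacted at 2.0 h

- free catalyst is single-handed; left-handed substrate and right-handed substrate are mirror images of each other, charged as a racemate, each of them at the stated concentration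
- the numbers in the tables scatter with a standard deviation of 1 percentage point
- an excess is below zero if the other one leads

Start from coupling partner, the limiting reagent: 38.4 mM charged against 64.0 mM of the substrates together. Allow one coupling partner per product. The coupling ceiling C, the part of the substrates together that the charged coupling partner can convert, is 60.0 %.

Now draw total product. Take the starting slope s from theta at 3.00 min: 0.0583 /min. Read the level L from the last 3 gamma totals, which have the same coupling partner charge: 55.0 %, which is 5 percentage points under C. At 15.0 min, theta, with twice gamma's impurity, trails gamma by 1.7 points, within the 2 points of scatter that a difference of 4 readings carries, so use L for this flask.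

Read the knee of the curve at τ = L/s = 9.42 min. An exponential with that τ gives 43.8 % at 15.0 min, and theta reads 45.6 %. The asked 2.0 h is 12.7 times τ, so expect this flask on L.

For the excess, pool left-handed and right-handed product over several readings. Theta's first 3 readings give 22.6 % for the early time, and gamma's last 3 give 34.5 % for the end.

The forecast, holding that “the flask is on its plateau” at the end, gives 21 %, 33 % and 53 %, each below my figures.

The flask gives 23.7 %, 31.5 % and 55.2 %.

    coupling partner + catalyst intermediate B → free catalyst + right-handed product (k = 1310 /M/min)
    free catalyst + left-handed substrate ⇌ catalyst intermediate A (K = 49.9 /M, k = 1420 /M/min)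
    coupling partner → decomposed reagent (k = 0.00930 /min)
    coupling partner + catalyst intermediate A → free catalyst + left-handed product (k = 2890 /M/min)
    2 free catalyst → spent catalyst B (k = 277 /M/min)
    free catalyst + impurity → spent catalyst A (k = 25400 /M/min)
    free catalyst + right-handed substrate ⇌ catalyst intermediate B (K = 18.0 /M, k = 3910 /M/min)

Against decomposition, coupling partner has a lifetime 1/k3 of 108 min, longer than the 5.73 min by which this flask has done half the turnover of free catalyst with left-handed substrate up to the asked time. At 2.00 h this flask keeps 0.019 % of its coupling partner charge against 62 % of its right-handed substrate, and its 3.11 mM of decomposed reagent lowers C to 55.1 %. The flask with 0.720 equiv of coupling partner, otherwise the same, has C = 36.0 %; its 1.40 mM of decomposed reagent lowers that to 33.8 %, and it reaches 33.9 %.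

All runs were generated by integration for substances that don't exist; scatter was added.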